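**Plan**
- Cuts: (a) the enyne C(sp)–C(sp2) bond, giving a 5-ethynyloxolane and (1E,3E,9E)-1-bromo-10-iododeca-1,3,9-triene; (b) the alkynyl–C5 bond, once C5 is raised to a lactone carbonyl; (c) in one operation the ring bonds C3–C4 and O1–C2, leaving a hex-5-enoate and iodoacetic acid.
- Forward: the oxolane ring arises first, as the γ-lactone, by an enantioselective copper-catalysed radical [3+2] carbo-lactonisation. It is opened at the acyl C5–O1 bond by an acetylide and reclosed at C5–O1 by SN2, so O1–C2 and C3–C4 are never broken. The side chain is joined last.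
- Stereochemistry: C2 (R) from the chiral ligand on copper in the key step. C5 (S) from catalyst-controlled Noyori transfer hydrogenation of the ynone followed by invertive Williamson closure, which gives 2,5-trans. The three E-alkenes come from syn-hydrozirconation/iodinolysis, a stabilised Wittig reaction and a Takai–Utimoto olefination.
- Enabling feature: in the oxolane, C2 carries only the unbranched ester chain and C3 and C4 are unsubstituted CH2 groups, so C2–C3 is a masked monosubstituted alkene. C4–C5–O1, with C5 a propargylic ether carbon reachable from a carbonyl by acetylide addition, is a masked acetic acid unit.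

Key step: step 2

Remark: the ester is carried as the tert-butyl ester from step 1 to step 8, because the C-5 alkoxides of steps 3 and 7 would lactonise onto a methyl ester.
Remark: in step 2 the (S,S) ligand is written; the antipode that delivers the (R)-lactone has to be fixed by experiment.
Remark: cyclopentadienyl ligands are drawn σ-bonded in the SMILES of zirconium compounds.

Step 1
Reactants: 1 hex-5-enoic acid
Product: 2 tert-butyl hex-5-enoate
Conditions: isobutene (excess), conc. H2SO4 (cat.), CH2Cl2, −20 °C → rt, sealed vessel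
Reagents that add atoms: isobutene, C=C(C)C
Why: Acid-catalysed addition of the carboxylic acid to isobutene (tert-butyl ester formation) should leave the far less basic monosubstituted alkene untouched.

Step 2
Reactants: 2 tert-butyl hex-5-enoate; 3 iodoacetic acid (1.5 equiv)
Product: 5 tert-butyl 4-[(2R)-5-oxooxolan-2-yl]butanoate, via racemic caesium 8-tert-butoxy-4-iodo-8-oxooctanoate 4 (not isolated)
Conditions: Cu(MeCN)4PF6 (10 mol %), (S,S)-t-Bu-box [2,2′-(propane-2,2-diyl)bis((4S)-4-tert-butyl-4,5-dihydro-1,3-oxazole)] (12 mol %), Cs2CO3 (0.8 equiv), MeCN, blue LEDs (450 nm), 0 °C → rt, degassed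
Reagents that add atoms: none
Why: Proposed new method: monovalent copper abstracts iodine from the iodoacetate to give the electrophilic carboxymethyl radical, which adds to the terminal CH2 of 2 and forms C3–C4; the secondary C-2 radical, which carries its own carboxylate, is captured by the box-ligated divalent copper as a six-membered alkyl carboxylato chelate of trivalent copper, and C–O reductive elimination closes the five-membered lactone (formally a 5-exo-tet closure of the carboxylate oxygen on C-2). The closest known reaction types are the copper-mediated atom-transfer addition–lactonisation of haloacetic acids with 1-alkenes (racemic), the copper/bis(oxazoline) enantioselective radical oxyfunctionalisation of alkenoic acids to lactones, and the photoinduced copper-catalysed enantioconvergent substitution of unactivated secondary alkyl halides. The only new stereocentre, C-2, is set by the chiral ligand on copper in the radical capture/reductive elimination. The step is stereoconvergent: racemic iodide 4 formed by iodine transfer should be returned to the same planar radical under irradiation and funnelled into one lactone enantiomer. Regioselectivity is secured by the monosubstituted alkene and the polarity match of the radical; chemoselectivity by the tert-butyl ester, which cannot act as a competing carboxylate; enantioselectivity by the tethered carboxylate, which makes the metallacycle rigid enough for the ligand to differentiate its faces.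

Step 3
Reactants: 5 tert-butyl 4-[(2R)-5-oxooxolan-2-yl]butanoate; 6 ethynyltrimethylsilane
Product: 8 tert-butyl (5R)-5-hydroxy-8-oxo-10-(trimethylsilyl)dec-9-ynoate, via lithium (trimethylsilyl)acetylide 7 (not isolated)
Conditions: 6, n-BuLi, THF, −78 °C; then 5, −78 °C; AcOH quench at −78 °C
Reagents that add atoms: none
Why: Acetylide addition to a γ-lactone stops at the tetrahedral lithium hemiketal at −78 °C and gives the γ-hydroxy ynone on work-up; the tert-butyl ester is inert, and only the acyl C5–O1 bond is cleaved.

Step 4
Reactants: 8 tert-butyl (5R)-5-hydroxy-8-oxo-10-(trimethylsilyl)dec-9-ynoate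
Product: 9 tert-butyl (5R)-8-oxo-5-[(triethylsilyl)oxy]-10-(trimethylsilyl)dec-9-ynoate
Conditions: TESOTf, 2,6-lutidine, CH2Cl2, −78 °C
Reagents that add atoms: triethylsilyl trifluoromethanesulfonate, CC[Si](CC)(CC)OS(=O)(=O)C(F)(F)F
Why: Silyl ether formation traps the open-chain tautomer and keeps the C-5 oxygen (the future ring oxygen) distinct from the oxygen to be activated.

Step 5
Reactants: 9 tert-butyl (5R)-8-oxo-5-[(triethylsilyl)oxy]-10-(trimethylsilyl)dec-9-ynoate
Product: 10 tert-butyl (5R,8R)-8-hydroxy-5-[(triethylsilyl)oxy]-10-(trimethylsilyl)dec-9-ynoate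
Conditions: Ru[(R,R)-TsDPEN](p-cymene) (2 mol %), i-PrOH, rt
Reagents that add atoms: none
Why: Noyori asymmetric transfer hydrogenation of an alkynyl ketone; the (R,R) catalyst should deliver hydride to the face that gives the (8R)-propargylic alcohol under catalyst control, independent of the remote C-5 centre.

Step 6
Reactants: 10 tert-butyl (5R,8R)-8-hydroxy-5-[(triethylsilyl)oxy]-10-(trimethylsilyl)dec-9-ynoate
Product: 11 tert-butyl (5R,8R)-8-[(methylsulfonyl)oxy]-5-[(triethylsilyl)oxy]-10-(trimethylsilyl)dec-9-ynoate
Conditions: Ms2O, Et3N, CH2Cl2, −40 → 0 °C; crude product used directly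
Reagents that add atoms: methanesulfonic anhydride, CS(=O)(=O)OS(C)(=O)=O
Why: O-sulfonylation with retention at C-8; the anhydride avoids chloride, which could displace a propargylic sulfonate.

Step 7
Reactants: 11 tert-butyl (5R,8R)-8-[(methylsulfonyl)oxy]-5-[(triethylsilyl)oxy]-10-(trimethylsilyl)dec-9-ynoate
Product: 13 tert-butyl 4-[(2R,5S)-5-ethynyloxolan-2-yl]butanoate, via tert-butyl (5R,8R)-5-hydroxy-8-[(methylsulfonyl)oxy]dec-9-ynoate 12 (not isolated)
Conditions: Bu4NF (3 equiv, 1 M in THF), THF, 0 °C → rt
Reagents that add atoms: none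
Why: Fluoride removes both silyl groups and the liberated C-5 alkoxide closes the ring by intramolecular Williamson etherification (5-exo-tet SN2) with inversion at the propargylic carbon, so (8R) becomes (5S) and the ring is 2,5-trans; the hindered tert-butyl ester does not lactonise.

Step 8
Reactants: 13 tert-butyl 4-[(2R,5S)-5-ethynyloxolan-2-yl]butanoate
Product: 14 methyl 4-[(2R,5S)-5-ethynyloxolan-2-yl]butanoate
Conditions: HCl (1.25 M in MeOH), rt → 40 °C
Reagents that add atoms: methanol, CO
Why: Acid-mediated transesterification (alkyl–oxygen cleavage of the tert-butyl ester followed by Fischer esterification); no stereocentre is acidic or ionisable under these conditions.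

Step 9
Reactants: 15 hept-6-yn-1-ol
Product: 17 (6E)-7-iodohept-6-en-1-ol, via O-zirconated (E)-alkenylzirconocene chloride 16 (not isolated)
Conditions: Cp2Zr(H)Cl (2.3 equiv), THF, rt, dark; then I2 (1.1 equiv), 0 °C; aqueous work-up
Reagents that add atoms: iodine, [I][I]
Why: Hydrozirconation (the first equivalent is consumed by the hydroxyl group) adds Zr–H syn with zirconium at the terminal carbon, and iodinolysis with retention gives the (E)-alkenyl iodide.

Step 10
Reactants: 17 (6E)-7-iodohept-6-en-1-ol
Product: 18 (6E)-7-iodohept-6-enal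
Conditions: Dess–Martin periodinane, CH2Cl2, rt
Reagents that add atoms: none
Why: Dess–Martin oxidation of a primary alcohol stops at the aldehyde and does not touch the alkenyl iodide.

Step 11
Reactants: 18 (6E)-7-iodohept-6-enal; 19 2-(triphenyl-λ5-phosphanylidene)acetaldehyde
Product: 20 (2E,8E)-9-iodonona-2,8-dienal
Conditions: toluene, 80 °C
Reagents that add atoms: none
Why: Wittig olefination with a stabilised ylide should give the (E)-enal; a slight deficit of ylide limits double homologation.

Step 12
Reactants: 20 (2E,8E)-9-iodonona-2,8-dienal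
Product: 21 (1E,3E,9E)-1-bromo-10-iododeca-1,3,9-triene
Conditions: CrBr2 (6 equiv), CHBr3 (2 equiv), THF, 0 °C → rt, dark
Reagents that add atoms: bromoform, BrC(Br)Br
Why: Takai–Utimoto olefination; the geminal dichromium species adds to the aldehyde and eliminates to the (E)-alkenyl bromide. The bromide salt of divalent chromium avoids halogen scrambling, and the alkenyl iodide is inert to divalent chromium in the absence of nickel.

Step 13
Reactants: 14 methyl 4-[(2R,5S)-5-ethynyloxolan-2-yl]butanoate; 21 (1E,3E,9E)-1-bromo-10-iododeca-1,3,9-triene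
Product: 22 methyl 4-[(2R,5S)-5-[(3E,9E,11E)-12-bromododeca-3,9,11-trien-1-yn-1-yl]oxolan-2-yl]butanoate
Conditions: Pd(PPh3)4 (5 mol %), CuI (10 mol %), i-Pr2NH, THF, rt, degassed, dark
Reagents that add atoms: none
Why: Sonogashira coupling; oxidative addition of zerovalent palladium to the alkenyl C–I bond is much faster than to the dienyl C–Br bond at room temperature, and the alkene geometry is retained.

**Compound list**
1 | hex-5-enoic acid | C=CCCCC(=O)O | starting material
2 | tert-butyl hex-5-enoate | C=CCCCC(=O)OC(C)(C)C | intermediate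
3 | iodoacetic acid | OC(=O)CI | starting material
4 | caesium 8-tert-butoxy-4-iodo-8-oxooctanoate (racemic) | [Cs+].[O-]C(=O)CCC(I)CCCC(=O)OC(C)(C)C | intermediate
5 | tert-butyl 4-[(2R)-5-oxooxolan-2-yl]butanoate | CC(C)(C)OC(=O)CCC[C@@H]1CCC(=O)O1 | intermediate
6 | ethynyltrimethylsilane | C#C[Si](C)(C)C | starting material
7 | lithium (trimethylsilyl)acetylide | [Li]C#C[Si](C)(C)C | intermediate
8 | tert-butyl (5R)-5-hydroxy-8-oxo-10-(trimethylsilyl)dec-9-ynoate | CC(C)(C)OC(=O)CCC[C@@H](O)CCC(=O)C#C[Si](C)(C)C | intermediate
9 | tert-butyl (5R)-8-oxo-5-[(triethylsilyl)oxy]-10-(trimethylsilyl)dec-9-ynoate | CC(C)(C)OC(=O)CCC[C@@H](O[Si](CC)(CC)CC)CCC(=O)C#C[Si](C)(C)C | intermediate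
10 | tert-butyl (5R,8R)-8-hydroxy-5-[(triethylsilyl)oxy]-10-(trimethylsilyl)dec-9-ynoate | CC(C)(C)OC(=O)CCC[C@@H](O[Si](CC)(CC)CC)CC[C@@H](O)C#C[Si](C)(C)C | intermediate
11 | tert-butyl (5R,8R)-8-[(methylsulfonyl)oxy]-5-[(triethylsilyl)oxy]-10-(trimethylsilyl)dec-9-ynoate | CC(C)(C)OC(=O)CCC[C@@H](O[Si](CC)(CC)CC)CC[C@@H](OS(C)(=O)=O)C#C[Si](C)(C)C | intermediate
12 | tert-butyl (5R,8R)-5-hydroxy-8-[(methylsulfonyl)oxy]dec-9-ynoate (formed as its alkoxide) | CC(C)(C)OC(=O)CCC[C@@H](O)CC[C@@H](OS(C)(=O)=O)C#C | intermediate
13 | tert-butyl 4-[(2R,5S)-5-ethynyloxolan-2-yl]butanoate | CC(C)(C)OC(=O)CCC[C@@H]1CC[C@@H](C#C)O1 | intermediate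
14 | methyl 4-[(2R,5S)-5-ethynyloxolan-2-yl]butanoate | COC(=O)CCC[C@@H]1CC[C@@H](C#C)O1 | intermediate
15 | hept-6-yn-1-ol | C#CCCCCCO | starting material
16 | (E)-[7-(chlorozirconocenyloxy)hept-1-en-1-yl]zirconocene chloride | Cl[Zr](OCCCCC/C=C/[Zr](Cl)(C1C=CC=C1)C1C=CC=C1)(C1C=CC=C1)C1C=CC=C1 | intermediate
17 | (6E)-7-iodohept-6-en-1-ol | OCCCCC/C=C/I | intermediate
18 | (6E)-7-iodohept-6-enal | O=CCCCC/C=C/I | intermediate
19 | 2-(triphenyl-λ5-phosphanylidene)acetaldehyde | O=CC=P(c1ccccc1)(c1ccccc1)c1ccccc1 | starting material
20 | (2E,8E)-9-iodonona-2,8-dienal | O=C/C=C/CCCC/C=C/I | intermediate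
21 | (1E,3E,9E)-1-bromo-10-iododeca-1,3,9-triene | Br/C=C/C=C/CCCC/C=C/I | intermediate
22 | methyl 4-[(2R,5S)-5-[(3E,9E,11E)-12-bromododeca-3,9,11-trien-1-yn-1-yl]oxolan-2-yl]butanoate | COC(=O)CCC[C@@H]1CC[C@@H](C#C/C=C/CCCC/C=C/C=C/Br)O1 | target

**Step count**
Total: 13 steps. Longest linear sequence: 9 steps (steps 1 to 8, then step 13).

**Steps most likely to fail**

Step 2. The enantioselective radical capture at copper may be outrun by racemic iodine transfer followed by uncatalysed SN2 lactonisation, or the unactivated secondary radical may be captured with poor facial discrimination. Fallback, from 2: epoxidation with m-CPBA in CH2Cl2 gives racemic tert-butyl 4-(oxiran-2-yl)butanoate F1. Jacobsen hydrolytic kinetic resolution with (R,R)-(salen)Co(OAc) (trivalent cobalt, 0.5 mol %) and 0.55 equiv of water is expected to leave tert-butyl 4-[(2R)-oxiran-2-yl]butanoate F2. Opening at the terminal carbon with diethyl malonate and NaOEt in EtOH, with lactonisation in the same pot, gives ethyl (5R)-5-[4-(tert-butoxy)-4-oxobutyl]-2-oxooxolane-3-carboxylate F3. Krapcho dealkoxycarbonylation (LiCl, wet DMSO, 140 °C) returns to the route at 5.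

Step 7. Elimination to the enyne, substitution by fluoride, or partial ionisation at the propargylic sulfonate may compete with the invertive ring closure. Fallback, from 5 (it bypasses steps 3 to 6 as well): reduction with i-Bu2AlH in CH2Cl2 at −78 °C and acetylation in the same pot (Ac2O, pyridine, DMAP) gives tert-butyl 4-[(2R)-5-acetoxyoxolan-2-yl]butanoate F4 as an anomer mixture. Substitution with tributyl[(trimethylsilyl)ethynyl]stannane and BF3·OEt2 in CH2Cl2 at −78 °C, in which the alkynyl group should enter the oxocarbenium ion mainly trans to the C-2 chain, gives after chromatographic removal of the cis isomer tert-butyl 4-[(2R,5S)-5-[(trimethylsilyl)ethynyl]oxolan-2-yl]butanoate F5. K2CO3 in MeOH removes the silyl group and returns to the route at 13.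

Step 13. Oxidative addition may not discriminate well enough between the alkenyl iodide and the dienyl bromide, and the alkyne may dimerise oxidatively. Fallback, from 14 and 20: Sonogashira coupling with the iodo dienal, which has no second halide (Pd(PPh3)4, CuI, i-Pr2NH, THF), gives methyl 4-[(2R,5S)-5-[(3E,9E)-11-oxoundeca-3,9-dien-1-yn-1-yl]oxolan-2-yl]butanoate F6. Takai–Utimoto bromo-olefination (CHBr3, CrBr2, THF) as the last step then arrives at 22.

**Further compounds**
F1 | step 2 | tert-butyl 4-(oxiran-2-yl)butanoate (racemic) | CC(C)(C)OC(=O)CCCC1CO1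
F2 | step 2 | tert-butyl 4-[(2R)-oxiran-2-yl]butanoate | CC(C)(C)OC(=O)CCC[C@@H]1CO1
F3 | step 2 | ethyl (5R)-5-[4-(tert-butoxy)-4-oxobutyl]-2-oxooxolane-3-carboxylate (C-3 epimers) | CC(C)(C)OC(=O)CCC[C@@H]1CC(C(=O)OCC)C(=O)O1
F4 | step 7 | tert-butyl 4-[(2R)-5-acetoxyoxolan-2-yl]butanoate (anomer mixture) | CC(C)(C)OC(=O)CCC[C@@H]1CCC(OC(C)=O)O1
F5 | step 7 | tert-butyl 4-[(2R,5S)-5-[(trimethylsilyl)ethynyl]oxolan-2-yl]butanoate | CC(C)(C)OC(=O)CCC[C@@H]1CC[C@@H](C#C[Si](C)(C)C)O1
F6 | step 13 | methyl 4-[(2R,5S)-5-[(3E,9E)-11-oxoundeca-3,9-dien-1-yn-1-yl]oxolan-2-yl]butanoate | COC(=O)CCC[C@@H]1CC[C@@H](C#C/C=C/CCCC/C=C/C=O)O1
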